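**Strategy.** The quinone ring (C1=O, C2–OH, C3–CH2R, C4=O, C5–OMe, C6–H) is cut into a C2–C3 silyl ynol ether carrying the finished octalin and a C4–C5–C6–C1 vinylketene. In one operation a Danheiser benzannulation joins them: photochemical Wolff rearrangement of an acyclic diazo enone, a [2+2] union that forges C3–C4 and closes a cyclobutenone, then 4π opening and 6π closure to the tetrasubstituted phenol. The step exploits C3 lying between two oxygen-bearing ring carbons (C2 and C4), the pattern that ketene/ynol ether polarity writes. The octalin comes from asymmetric conjugate addition, enolate propargylation and cationic ring A closure; phenol oxidation at C1 finishes.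

Key step: step 7

Assumption: the sense of induction of the phosphoramidite ligand in step 1 has to be matched by experiment; the ligand enantiomer that delivers the (3S) centre is used.

Remark: "Oct" stands for (1R,2S)-1,2,5,5-tetramethyl-1,2,3,4,5,6,7,8-octahydronaphthalen-1-yl (methyl groups at C1 and C2 cis, CH2 substituent at C1 trans to the C2 methyl, tetrasubstituted C4a=C8a alkene). Quinone atoms are numbered as in the strategy paragraph.

**Step 1**
Reactants: 1 2-methylcyclohex-2-en-1-one
Product: 3 {[(3S)-2,3-dimethylcyclohex-1-en-1-yl]oxy}trimethylsilane, via aluminium enolate 2 (not isolated)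
Conditions: Me3Al, copper thiophene-2-carboxylate (CuTC, monovalent copper, 2 mol%), binaphthol-derived N,N-bis(1-phenylethyl)phosphoramidite (4 mol%), Et2O, −30 °C; then Me3SiOTf, THF, −30 → 0 °C
Reagents that add atoms: trimethylaluminium C[Al](C)C; trimethylsilyl trifluoromethanesulfonate C[Si](C)(C)OS(=O)(=O)C(F)(F)F
Why: Copper-catalysed asymmetric conjugate addition of Me3Al to a 2-substituted cyclohexenone should set the C3 centre (S) through face selection by the chiral copper–phosphoramidite complex, and O-silylation of the aluminium enolate fixes the tetrasubstituted enolate regiochemistry.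

**Step 2**
Reactants: 3 {[(3S)-2,3-dimethylcyclohex-1-en-1-yl]oxy}trimethylsilane; 4 3-bromo-1-(trimethylsilyl)prop-1-yne
Product: 6 (2R,3S)-2,3-dimethyl-2-[3-(trimethylsilyl)prop-2-yn-1-yl]cyclohexan-1-one, via lithium enolate 5 (not isolated)
Conditions: MeLi, THF, 0 °C → rt; then 4, HMPA, −78 → −20 °C
Reagents that add atoms: none
Why: Regiospecific enolate generation from the silyl enol ether followed by SN2 enolate alkylation should place the propargyl group anti to the pseudoaxial C3 methyl group, setting the quaternary centre (2R) with the two methyl groups cis.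

**Step 3**
Reactants: 6 (2R,3S)-2,3-dimethyl-2-[3-(trimethylsilyl)prop-2-yn-1-yl]cyclohexan-1-one; 7 5-bromo-2-methylpent-2-ene
Product: 9 (2R,3S)-2,3-dimethyl-1-(4-methylpent-3-en-1-yl)-2-[3-(trimethylsilyl)prop-2-yn-1-yl]cyclohexan-1-ol (both C1 epimers), via Grignard reagent 8 (not isolated)
Conditions: 7, Mg, THF, rt; then 6, LaCl3·2LiCl, THF, 0 °C; aq. NH4Cl
Reagents that add atoms: none
Why: Lanthanum-chloride-promoted Grignard 1,2-addition should outrun enolisation of the hindered ketone, and the new carbinol centre may form as a mixture because it becomes sp2 in step 4.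

**Step 4**
Reactants: 9 (2R,3S)-2,3-dimethyl-1-(4-methylpent-3-en-1-yl)-2-[3-(trimethylsilyl)prop-2-yn-1-yl]cyclohexan-1-ol
Product: 12 (1R,2S)-1,2,5,5-tetramethyl-1-(prop-2-yn-1-yl)-1,2,3,4,5,6,7,8-octahydronaphthalene, via diene 10 (not isolated), via silylalkyne 11 (not isolated)
Conditions: MeSO3H, CH2Cl2, −20 → 0 °C; then K2CO3, MeOH, rt
Reagents that add atoms: none
Why: E1 dehydration followed by cation–olefin cyclisation (tertiary cation at the prenyl terminus onto the ring alkene) should close ring A, with proton loss from the ring-fusion cation giving the thermodynamically favoured tetrasubstituted alkene, after which base-mediated protodesilylation frees the alkyne; no stereocentre is formed and neither existing centre is epimerisable.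

**Step 5**
Reactants: 12 (1R,2S)-1,2,5,5-tetramethyl-1-(prop-2-yn-1-yl)-1,2,3,4,5,6,7,8-octahydronaphthalene
Product: 15 triisopropyl[(3-Oct-prop-1-yn-1-yl)oxy]silane, via lithium acetylide 13 (not isolated), via lithium ynolate 14 (not isolated)
Conditions: n-BuLi, THF, −78 °C; LiOOtBu (from t-BuOOH and LiN(SiMe3)2), −78 → 0 °C; then iPr3SiOTf, −78 → 0 °C
Reagents that add atoms: lithium tert-butyl peroxide CC(C)(C)OO[Li]; triisopropylsilyl trifluoromethanesulfonate CC(C)[Si](OS(=O)(=O)C(F)(F)F)(C(C)C)C(C)C
Why: Oxidation of a lithium acetylide by a lithium alkyl peroxide to the ynolate and O-silylation with a bulky silyl triflate is the standard acetylide-oxidation route to triisopropylsilyl ynol ethers and touches no stereocentre.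

**Step 6**
Reactants: 16 (E)-4-methoxybut-3-en-2-one
Product: 18 (E)-1-diazo-4-methoxybut-3-en-2-one, via trifluoroacetyl diketone 17 (not isolated)
Conditions: LiN(SiMe3)2, THF, −78 °C; CF3CO2CH2CF3; then MsN3, Et3N, H2O, MeCN, rt
Reagents that add atoms: methanesulfonyl azide CS(=O)(=O)N=[N+]=[N-]
Why: Detrifluoroacetylative diazo transfer (kinetic enolate trifluoroacetylation, then Regitz-type diazo transfer with loss of the trifluoroacetyl group) is the established way to make α'-diazo enones and should leave the (E)-β-methoxy enone intact.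

**Step 7**
Reactants: 15 triisopropyl[(3-Oct-prop-1-yn-1-yl)oxy]silane; 18 (E)-1-diazo-4-methoxybut-3-en-2-one
Product: 23 6-methoxy-2-(Oct-methyl)-3-[(triisopropylsilyl)oxy]phenol, via vinylketene 19 (not isolated), via vinylcyclobutenone 20 (not isolated), via dienylketene 21 (not isolated), via cyclohexadienone 22 (not isolated)
Conditions: hν (254 nm, low-pressure Hg lamp), degassed CH2Cl2, rt, 18 added in portions; then toluene, 80 °C
Reagents that add atoms: none
Why: Irradiation of 18 triggers a photochemical Wolff rearrangement to vinylketene 19, whose electrophilic ketene carbon is attacked by the nucleophilic, CH2-bearing carbon of ynol ether 15 in a regiospecific [2+2] cycloaddition that forges the quinone C3–C4 bond and closes cyclobutenone 20. 4π electrocyclic opening of 20 gives dienylketene 21, 6π electrocyclisation (forming C4–C5) gives dienone 22, and enolisation delivers phenol 23. The closest known reaction type is the Danheiser benzannulation in its diazo ketone form, which is established for silyl ynol ethers and gives resorcinol monosilyl ethers with the alkyne substituent between the two oxygens. Two rings close, the temporary four-membered ring by [2+2] cycloaddition and the six-membered carbocycle by disrotatory 6π electrocyclisation. No lasting stereocentre is created (the sp3 centres of 20 and 22 vanish on aromatisation) and the two octalin centres are remote and untouched. The step needs regioselectivity in the [2+2] event, secured by ynol ether polarisation against the ketene carbonyl carbon, and chemoselectivity, secured by the inertness of the tetrasubstituted alkene toward ketenes and 254 nm light.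

**Step 8**
Reactants: 23 6-methoxy-2-(Oct-methyl)-3-[(triisopropylsilyl)oxy]phenol
Product: 24 4-methoxy-2-(Oct-methyl)benzene-1,3-diol
Conditions: Bu4NF, AcOH, THF, 0 °C
Reagents that add atoms: none
Why: Fluoride-mediated cleavage of an aryl silyl ether, buffered with acetic acid so that the electron-rich resorcinol stays protonated, is a standard deprotection.

**Step 9**
Reactants: 24 4-methoxy-2-(Oct-methyl)benzene-1,3-diol
Product: 25 2-hydroxy-5-methoxy-3-(Oct-methyl)cyclohexa-2,5-diene-1,4-dione
Conditions: (KSO3)2NO (Fremy's salt), KH2PO4 buffer, acetone/H2O, rt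
Reagents that add atoms: potassium nitrosodisulfonate [O]N(S(=O)(=O)[O-])S(=O)(=O)[O-].[K+].[K+]
Why: In this Teuber oxidation the nitroxyl radical should oxidise the phenol and couple at the only free position that is para to one hydroxyl and ortho to the other (quinone C1), giving the 2-hydroxy-1,4-benzoquinone directly while the tetrasubstituted alkene is inert to the one-electron oxidant.

**Compound list**
1 | 2-methylcyclohex-2-en-1-one | CC1=CCCCC1=O | starting material
2 | dimethyl{[(3S)-2,3-dimethylcyclohex-1-en-1-yl]oxy}alumane (aluminium enolate, not isolated) | C[Al](C)OC1=C(C)[C@@H](C)CCC1 | intermediate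
3 | {[(3S)-2,3-dimethylcyclohex-1-en-1-yl]oxy}trimethylsilane | C[Si](C)(C)OC1=C(C)[C@@H](C)CCC1 | intermediate
4 | 3-bromo-1-(trimethylsilyl)prop-1-yne | C[Si](C)(C)C#CCBr | starting material
5 | lithium (3S)-2,3-dimethylcyclohex-1-en-1-olate (not isolated) | [Li]OC1=C(C)[C@@H](C)CCC1 | intermediate
6 | (2R,3S)-2,3-dimethyl-2-[3-(trimethylsilyl)prop-2-yn-1-yl]cyclohexan-1-one | C[Si](C)(C)C#CC[C@@]1(C)C(=O)CCC[C@@H]1C | intermediate
7 | 5-bromo-2-methylpent-2-ene | CC(C)=CCCBr | starting material
8 | (4-methylpent-3-en-1-yl)magnesium bromide (not isolated) | CC(C)=CCC[Mg]Br | intermediate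
9 | (2R,3S)-2,3-dimethyl-1-(4-methylpent-3-en-1-yl)-2-[3-(trimethylsilyl)prop-2-yn-1-yl]cyclohexan-1-ol, both C1 epimers | C[Si](C)(C)C#CC[C@@]1(C)C(O)(CCC=C(C)C)CCC[C@@H]1C | intermediate
10 | trimethyl{3-[(1R,6S)-1,6-dimethyl-2-(4-methylpent-3-en-1-yl)cyclohex-2-en-1-yl]prop-1-yn-1-yl}silane (not isolated) | C[Si](C)(C)C#CC[C@@]1(C)C(CCC=C(C)C)=CCC[C@@H]1C | intermediate
11 | trimethyl(3-Oct-prop-1-yn-1-yl)silane (not isolated) | C[Si](C)(C)C#CC[C@@]1(C)C2=C(CC[C@@H]1C)C(C)(C)CCC2 | intermediate
12 | (1R,2S)-1,2,5,5-tetramethyl-1-(prop-2-yn-1-yl)-1,2,3,4,5,6,7,8-octahydronaphthalene | C#CC[C@@]1(C)C2=C(CC[C@@H]1C)C(C)(C)CCC2 | intermediate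
13 | lithium acetylide of 12 (not isolated) | [Li]C#CC[C@@]1(C)C2=C(CC[C@@H]1C)C(C)(C)CCC2 | intermediate
14 | lithium 3-Oct-prop-1-yn-1-olate (ynolate, not isolated) | [Li]OC#CC[C@@]1(C)C2=C(CC[C@@H]1C)C(C)(C)CCC2 | intermediate
15 | triisopropyl[(3-Oct-prop-1-yn-1-yl)oxy]silane | CC(C)[Si](OC#CC[C@@]1(C)C2=C(CC[C@@H]1C)C(C)(C)CCC2)(C(C)C)C(C)C | intermediate
16 | (E)-4-methoxybut-3-en-2-one | CO/C=C/C(C)=O | starting material
17 | (E)-1,1,1-trifluoro-6-methoxyhex-5-ene-2,4-dione (not isolated) | CO/C=C/C(=O)CC(=O)C(F)(F)F | intermediate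
18 | (E)-1-diazo-4-methoxybut-3-en-2-one | CO/C=C/C(=O)C=[N+]=[N-] | intermediate
19 | (E)-4-methoxybuta-1,3-dien-1-one (vinylketene, not isolated) | CO/C=C/C=C=O | intermediate
20 | 4-[(E)-2-methoxyethenyl]-2-(Oct-methyl)-3-[(triisopropylsilyl)oxy]cyclobut-2-en-1-one (not isolated) | O=C1C(C[C@@]2(C)C3=C(CC[C@@H]2C)C(C)(C)CCC3)=C(O[Si](C(C)C)(C(C)C)C(C)C)C1/C=C/OC | intermediate
21 | 6-methoxy-2-(Oct-methyl)-3-[(triisopropylsilyl)oxy]hexa-1,3,5-trien-1-one, ketene carbon and C5 cis on C3=C4, 5E (not isolated) | O=C=C(C[C@@]1(C)C2=C(CC[C@@H]1C)C(C)(C)CCC2)/C(O[Si](C(C)C)(C(C)C)C(C)C)=C\C=C\OC | intermediate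
22 | 6-methoxy-2-(Oct-methyl)-3-[(triisopropylsilyl)oxy]cyclohexa-2,4-dien-1-one (not isolated) | O=C1C(C[C@@]2(C)C3=C(CC[C@@H]2C)C(C)(C)CCC3)=C(O[Si](C(C)C)(C(C)C)C(C)C)C=CC1OC | intermediate
23 | 6-methoxy-2-(Oct-methyl)-3-[(triisopropylsilyl)oxy]phenol | COc1ccc(O[Si](C(C)C)(C(C)C)C(C)C)c(C[C@@]2(C)C3=C(CC[C@@H]2C)C(C)(C)CCC3)c1O | intermediate
24 | 4-methoxy-2-(Oct-methyl)benzene-1,3-diol | COc1ccc(O)c(C[C@@]2(C)C3=C(CC[C@@H]2C)C(C)(C)CCC3)c1O | intermediate
25 | 2-hydroxy-5-methoxy-3-{[(1R,2S)-1,2,5,5-tetramethyl-1,2,3,4,5,6,7,8-octahydronaphthalen-1-yl]methyl}cyclohexa-2,5-diene-1,4-dione | COC1=CC(=O)C(O)=C(C[C@@]2(C)C3=C(CC[C@@H]2C)C(C)(C)CCC3)C1=O | target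

**Totals.** 9 steps in all. The longest linear sequence is 8 steps (steps 1–5 and 7–9); step 6 is a one-step side branch.

**Steps most likely to fail**

Step 7. The electron-rich vinylketene may be consumed by dimerisation or by O-acylation of the product phenol faster than the hindered ynol ether captures it, or the siloxycyclobutenone may resist ring opening. The fallback closes the same C3–C4 bond by a Moore rearrangement and sets out from alkyne 12. Its lithium acetylide (n-BuLi) is added to dimethyl squarate to give 4-hydroxy-2,3-dimethoxy-4-(3-Oct-prop-1-yn-1-yl)cyclobut-2-en-1-one F1. 1,2-Reduction of the vinylogous ester carbonyl (LiAlH(OtBu)3) gives 2,3-dimethoxy-1-(3-Oct-prop-1-yn-1-yl)cyclobut-2-ene-1,4-diol F2. Selective activation of the secondary carbinol (TFAA, 2,6-lutidine, then aqueous work-up) effects a Stork–Danheiser transposition to 4-hydroxy-2-methoxy-4-(3-Oct-prop-1-yn-1-yl)cyclobut-2-en-1-one F3. Thermolysis in toluene at 110 °C (4π opening to the alkynylketene, ring closure between the ketene carbon and the distal alkyne carbon, hydrogen transfer) gives 2-methoxy-6-(Oct-methyl)cyclohexa-2,5-diene-1,4-dione F4. Nucleophilic epoxidation of the non-methoxylated double bond (H2O2, Na2CO3) gives 3-methoxy-1-(Oct-methyl)-7-oxabicyclo[4.1.0]hept-3-ene-2,5-dione F5, and acid-induced epoxide isomerisation (H2SO4 on SiO2) installs the C2 hydroxyl and returns to the route at 25.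

Step 4. Proton loss from the ring-fusion cation toward the less substituted position, or hydride or methyl migration before proton loss, would erode the tetrasubstituted alkene; acid-promoted hydration of the alkynylsilane is a further loss channel. The fallback moves ring A closure into a radical manifold and sets out from alcohol 9. Dehydration under non-ionising conditions (Burgess reagent, benzene, 50 °C) gives diene 10, now isolated. Hydrogen-atom-transfer-initiated cycloisomerisation (Co(salen)Cl, trivalent cobalt, catalytic PhSiH3, benzene, rt) should generate the tertiary radical at the prenyl terminus, which adds 6-endo to the ring alkene; the resulting tertiary radical is dehydrogenated by the cobalt catalyst to give silylalkyne 11. K2CO3/MeOH then returns to the route at 12.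

Step 3. Enolisation or incomplete addition at a ketone flanked by a quaternary carbon would stall the sequence. The fallback replaces carbonyl addition by cross-coupling and sets out from ketone 6. Enolisation in the only possible direction and O-triflation (KN(SiMe3)2, PhNTf2, THF, −78 °C) give (5S,6R)-5,6-dimethyl-6-[3-(trimethylsilyl)prop-2-yn-1-yl]cyclohex-1-en-1-yl trifluoromethanesulfonate F6. Negishi coupling (Pd(PPh3)4, zerovalent palladium) with (4-methylpent-3-en-1-yl)zinc bromide, made from Grignard reagent 8 and ZnBr2, gives diene 10 directly, where the route is rejoined for the cyclisation and desilylation of step 4.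

**Further compounds**
F1 | step 7 | 4-hydroxy-2,3-dimethoxy-4-(3-Oct-prop-1-yn-1-yl)cyclobut-2-en-1-one | COC1=C(OC)C(O)(C#CC[C@@]2(C)C3=C(CC[C@@H]2C)C(C)(C)CCC3)C1=O
F2 | step 7 | 2,3-dimethoxy-1-(3-Oct-prop-1-yn-1-yl)cyclobut-2-ene-1,4-diol | COC1=C(OC)C(O)(C#CC[C@@]2(C)C3=C(CC[C@@H]2C)C(C)(C)CCC3)C1O
F3 | step 7 | 4-hydroxy-2-methoxy-4-(3-Oct-prop-1-yn-1-yl)cyclobut-2-en-1-one | COC1=CC(O)(C#CC[C@@]2(C)C3=C(CC[C@@H]2C)C(C)(C)CCC3)C1=O
F4 | step 7 | 2-methoxy-6-(Oct-methyl)cyclohexa-2,5-diene-1,4-dione | COC1=CC(=O)C=C(C[C@@]2(C)C3=C(CC[C@@H]2C)C(C)(C)CCC3)C1=O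
F5 | step 7 | 3-methoxy-1-(Oct-methyl)-7-oxabicyclo[4.1.0]hept-3-ene-2,5-dione | COC1=CC(=O)C2OC2(C[C@@]3(C)C4=C(CC[C@@H]3C)C(C)(C)CCC4)C1=O
F0 | step 4 | none | none
F6 | step 3 | (5S,6R)-5,6-dimethyl-6-[3-(trimethylsilyl)prop-2-yn-1-yl]cyclohex-1-en-1-yl trifluoromethanesulfonate | C[Si](C)(C)C#CC[C@@]1(C)C(OS(=O)(=O)C(F)(F)F)=CCC[C@@H]1C
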